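**The easy step.** The midnight flask is the alpha recipe in the same kind of closed flask, stopped at 2.0 min, so alpha's reading at 120 s, 37.0%, was already a first answer for midnight. I wanted a second way to that number which did not use that reading, and one that could also serve the other set-ups.

in all of them: free catalyst 5 mol%

|  | substrate | reagent | impurity | remark | time |
|---|---|---|---|---|---|
| alpha | 0.063 M | 3 equiv | 0.55 mM | run made earlier |  |
| zeta | 0.063 M | 3 equiv | 1.1 mM | run made earlier |  |
| dawn | 0.063 M | 3.00 equiv | 0.55 mM | a single well-mixed tank run continuously and read at steady state, 2.0 min in it on average |  |
| summer | 0.063 M (fed, over 1.60 min) | 3.00 equiv | 0.55 mM | all but substrate at the start; substrate goes in evenly over 1.60 min, the run ends at 2.0 min | 2.0 min |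
| autumn | 0.063 M | 3.00 equiv (fed, over 1.60 min) | 0.55 mM | a stirred flask in which reagent is dosed at a steady rate over 1.60 min without added volume, worked up at 2.0 min | 2.0 min |
| midnight | 0.063 M | 3.00 equiv | 0.55 mM | a closed flask charged with all of it at once and left for 2.0 min | 2.0 min |

- alpha (time / s: target / %): 20.0: 7.2; 40.0: 15.9; 60.0: 21.9; 80.0: 28.0; 90.0: 29.7; 120: 37.0
- zeta (time / s: target / %): 10.0: 2.3; 12.0: 4.0

(readings scatter by 0.5 percentage points)

- the set-up with the highest amount of target at the outlet or at the end, in percent of the substrate put in ("none" if the first two lie within 2 percentage points) (dawn / summer / autumn / midnight / none)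
- amount of target at the outlet or at the end, in percent of the substrate put in, dawn
- amount of target at the outlet or at the end, in percent of the substrate put in, summer
- amount of target at the outlet or at the end, in percent of the substrate put in, autumn
- amount of target at the outlet or at the end, in percent of the substrate put in, midnight

- the stated concentrations are those of everything mixed, before any reaction; amounts are the same in each set-up
- the feed brings no volume worth counting
- the earlier runs were made in a closed, stirred flask

**Two ways.** I took alpha's reading at 90.0 s, 29.7%, and carried it to 2.0 min. A straight line through the fraction made gave 39.6%. The fraction not yet target gave a constant, the negative logarithm of that fraction divided by the time, 0.00392 s⁻¹, a pseudo-first-order constant. It projected 37.5%.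

**Which one cheats.** Against the reading, with its scatter of 0.5 percentage points, the fraction left was off by 0.50 points and the line by 2.6 points. The line cheats: it keeps the early rate, yet alpha made target more slowly late than early.

**The other set-ups.** In the dawn tank, at an average stay of 2.0 min, the fraction left is one over one plus the constant times the stay, so I expected 32.0%. In the summer flask each portion of substrate reacts from its own entry, and averaging over the feed gave 75.9% left, so 24.1% made. Both earlier runs used 3 equiv of reagent, so they could not show how the autumn flask responds to dosing. If the rate follows the reagent present, I expected 24.6%; if it ignores reagent, 37.5%. I committed to midnight as best, since its projection exceeded dawn's and summer's and reached the top of autumn's range.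

**Forecast and result.** The forecast, its values a little apart from mine, named midnight with 31% for dawn, 25% for summer, 25.5% for autumn and 37.5% for midnight, holding that the charge of reagent “can't reveal the reagent order” and assuming a rate proportional to substrate and to reagent. The flasks gave 28.7% for dawn, 26.9% for summer, 29.7% for autumn and 36.9% for midnight, so midnight was best.

    reagent + free catalyst ⇌ catalyst intermediate A (K = 4.60 M⁻¹, k = 170 M⁻¹ s⁻¹)
    substrate + catalyst intermediate A → catalyst intermediate B (k = 7.50 M⁻¹ s⁻¹)
    catalyst intermediate B → by-product + catalyst intermediate C (k = 0.480 s⁻¹)
    catalyst intermediate C ⇌ catalyst intermediate D (K = 1.10, k = 0.510 s⁻¹)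
    catalyst intermediate D → free catalyst + target (k = 3.60 s⁻¹)
    free catalyst + impurity → spent catalyst (k = 16000 M⁻¹ s⁻¹)
    target ⇌ isomer of the product (K = 2.10, k = 0.00310 s⁻¹)

**Where it stood.** By 2.00 min in the midnight flask, impurity stood at 0% of its charge and spent catalyst at 17.5% of the catalyst charged. Target had been passing into isomer of the product while substrate was still present. My fraction not yet target for midnight, 62.5%, stood there as substrate 54.5%, isomer 7.14% and 1.38% of the substrate charged held on catalyst intermediates B, C and D, together 63.1%. For the summer flask the same constant gave 75.9%, and at 2.00 min that flask held substrate 67.7%, isomer 3.75% and 1.61% of the substrate charged on those same intermediates, together 73.1%.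

The readings are simulated with made-up constants, noise included.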